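**Retrosynthetic overview** (C numbers follow the daucane skeleton of the target: C1 quaternary ring-fusion carbon, C2 angelate carbinol, C4 isopropyl carbinol, C5 ring-fusion CH, C6 aroate carbinol, C8=C9 ring alkene)
- Target ⇒ phenol deprotection, C6 aroylation, hydroxyl-directed reduction of a C6 ketone and C2 angeloylation of a trans-fused hydroazulenone diol.
- Key disconnection: the C1–C2 bond together with the seven-membered ring. A siloxycyclopropane (C1, C5, C6; OTBS on C6) fused to a cyclohexene attacks a tethered C2 aldehyde through C1; cleavage of the C1–C6 bond enlarges the six-membered ring to the cycloheptenone while the five-membered ring closes.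
- Enabling feature: oxygenated C6 and quaternary C1 are both bonded to C5, so C1–C5–C6 can be folded into a donor-substituted cyclopropane on the six-membered ring C6–C7–C8=C9–C10–C1. Its strain and the C6 oxygen drive C1 onto C2, and the cis-1,3 oxygens at C2 and C4 allow chelation control.
- Cyclopropane ⇒ asymmetric cyclopropanation of the silyl dienol ether from Birch reduction of silylated 2,5-dimethylphenol (it carries both methyl groups and the C8=C9 alkene); side chain C4–C3–C2 by ester → isopropyl ketone → vinyl addition → hydroboration/oxidation.
- Ring order: six-membered ring (from the arene) → cyclopropane → seven- and five-membered rings together in the key step.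

Key step: step 8

Remark: the sense of asymmetric induction of the copper bis(oxazoline) catalyst on the tetrasubstituted silyl enol ether is to be established on the first run; the ligand antipode that gives the cyclopropane enantiomer drawn below is to be used.

**Step 1**
Reactants: 1 2,5-dimethylphenol
Product: 2 aryl TBS ether
Conditions: TBSCl, imidazole, DMF, rt
Reagents that add atoms: tert-butyldimethylsilyl chloride, CC(C)(C)[Si](C)(C)Cl
Why: Standard O-silylation of a phenol gives a silyl ether that survives dissolving-metal reduction and later serves as the bulky cyclopropane substituent and as the leaving silyl group.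

**Step 2**
Reactants: 2 aryl TBS ether
Product: 3 silyl dienol ether
Conditions: Li, NH3(l), THF, tBuOH, −78 → −33 °C; solid NH4Cl
Reagents that add atoms: none
Why: Birch reduction of an aryl silyl ether protonates the two unsubstituted carbons C3 and C6 of the arene, so oxygen and both methyl groups stay on the two isolated double bonds and the tetrasubstituted silyl enol ether is formed regiospecifically.

**Step 3**
Reactants: 3 silyl dienol ether
Product: 4 exo siloxycyclopropane ester
Conditions: ethyl diazoacetate (syringe pump), [Cu(MeCN)4]PF6 (2 mol %), chiral 2,2'-isopropylidenebis(4-tert-butyl-2-oxazoline) (2.4 mol %, the enantiomer that gives 4), CH2Cl2, 0 °C → rt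
Reagents that add atoms: ethyl diazoacetate, CCOC(=O)C=[N+]=[N-]
Why: Copper-carbene [2+1] cyclopropanation occurs at the electron-rich silyl enol ether and not at the trisubstituted alkene; the bis(oxazoline) ligand selects the alkene face (both ring-fusion carbons) and the ester should turn away from the ring methylenes (exo, cis to OTBS and CH3), a minor endo isomer being removed by chromatography.

**Step 4**
Reactants: 4 exo siloxycyclopropane ester
Product: 6 exo isopropyl ketone, via Weinreb amide 5 (not isolated)
Conditions: MeNH(OMe)·HCl, iPrMgCl (excess), THF, −20 °C → rt; aq. NH4Cl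
Reagents that add atoms: isopropylmagnesium chloride, CC(C)[Mg]Cl
Why: One-pot ester → Weinreb amide → ketone sequence, in which the chloromagnesium amide aminolyses the ester and the chelated tetrahedral intermediate stops the Grignard addition at the ketone; no stereocentre is touched.

**Step 5**
Reactants: 6 exo isopropyl ketone
Product: 7 tertiary vinyl carbinol
Conditions: vinylmagnesium bromide, CeCl3 (anhydrous), THF, −78 → 0 °C; aq. NH4Cl
Reagents that add atoms: vinylmagnesium bromide, C=C[Mg]Br
Why: Organocerium 1,2-addition to a hindered enolisable ketone; the carbonyl should adopt the bisected rotamer with oxygen over the cyclopropane and isopropyl outward, and vinyl should enter from the side of the ring-fusion methyl, anti to the bulky OTBS group, which sets C4 with its oxygen syn to C6.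

**Step 6**
Reactants: 7 tertiary vinyl carbinol
Product: 9 1,3-diol, via trialkylborane 8 (not isolated)
Conditions: 9-BBN, THF, 0 °C → rt; then aq. NaOH, H2O2, 0 °C
Reagents that add atoms: hydrogen peroxide, OO
Why: Anti-Markovnikov hydroboration–oxidation, in which 9-BBN selects the monosubstituted vinyl group over the trisubstituted ring alkene and the basic work-up spares the acid-labile siloxycyclopropyl carbinol.

**Step 7**
Reactants: 9 1,3-diol
Product: 10 β-hydroxy aldehyde
Conditions: nPr4N[RuO4] (5 mol %), NMO, 4 Å MS, CH2Cl2, 0 °C → rt
Reagents that add atoms: none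
Why: Ley–Griffith oxidation under neutral conditions converts the primary alcohol into the aldehyde while the tertiary alcohol cannot be oxidised; the aldehyde is used crude at once.

**Step 8**
Reactants: 10 β-hydroxy aldehyde
Product: 12 trans-hydroazulenone diol, via methylaluminium dialkoxide 11 (not isolated)
Conditions: Me2AlCl (2.5 equiv), CH2Cl2, −78 → −30 °C; then 1 M HCl, 0 °C
Reagents that add atoms: none
Why: Proposed new method: Me2AlCl deprotonates the tertiary hydroxyl (methane is lost) and the resulting chloro(methyl)aluminium alkoxide chelates and activates the aldehyde; the strained C1–C6 cyclopropane bond, polarised by the OTBS group on C6, then attacks C2 through its back lobe at C1 (homo-Mukaiyama aldol, SE2 with inversion), C6 turns into a silyloxocarbenium ion that loses TBSCl, and the six-membered ring is thereby enlarged to the cycloheptenone while the cyclopentane closes, the release of about 27 kcal/mol of ring strain paying for the congested quaternary centre. The closest known reaction type is the Lewis-acid-promoted cyclisation of cyclopropyl silyl ethers, used as homoenol ethers, onto tethered aldehydes and oxocarbenium ions, where an unsubstituted cyclopropane carbon attacks; attack through a fully substituted ring-fusion carbon with cleavage of the internal bond has so far been shown only for the oxidative FeCl3 ring enlargement of 1-siloxybicyclo[n.1.0]alkanes. The five-membered ring closes 5-exo-trig with respect to the C=O group; the seven-membered ring is not closed but formed by ring enlargement of the cyclohexene. C1 is set by inversion, C2 entering anti to the departing C6 because the front side is shielded by the C1 methyl group, so the exo position of the side chain in 10 (cis to that methyl) becomes the trans ring fusion. C2 is set by the six-membered aluminium chelate, which holds the carbonyl oxygen syn to O4 and can therefore only lead to the cis-1,3-diol. The step needs regioselection between the two oxygen-activated cyclopropane bonds and chemoselection against ionisation of the tertiary cyclopropylcarbinol: the three-atom tether reaches only C1 (attack at C5 would close a four-membered ring), and Me2AlCl scavenges protons while an aluminium alkoxide is a poor leaving group at low temperature.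

**Step 9**
Reactants: 12 trans-hydroazulenone diol
Product: 13 C2 angelate
Conditions: angelic acid, 2,4,6-trichlorobenzoyl chloride, Et3N, toluene, rt; filtration; then 12, toluene, 75 °C
Reagents that add atoms: angelic acid, C/C=C(/C)C(O)=O
Why: Yamaguchi-type mixed-anhydride esterification without a nucleophilic catalyst acylates the only secondary hydroxyl and keeps the (Z)-geometry of the angelate, the tertiary C4 hydroxyl being inert.

**Step 10**
Reactants: 13 C2 angelate
Product: 14 C6 alcohol
Conditions: Me4N[BH(OAc)3], MeCN/AcOH, −30 °C
Reagents that add atoms: none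
Why: Evans–Saksena hydroxyl-directed reduction, in which the C4 hydroxyl binds boron and delivers hydride to the face of the C6 ketone syn to it, so the new C6 hydroxyl is anti to the C4 hydroxyl (cis to H5) and the enoate is untouched.

**Step 11**
Reactants: 14 C6 alcohol
Product: 15 C6 4-acetoxybenzoate
Conditions: 4-acetoxybenzoyl chloride, Et3N, DMAP (cat.), CH2Cl2, 0 °C → rt
Reagents that add atoms: 4-acetoxybenzoyl chloride, CC(=O)Oc1ccc(cc1)C(Cl)=O
Why: DMAP-catalysed acylation of the secondary C6 hydroxyl, the tertiary C4 hydroxyl not reacting.

**Step 12**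
Reactants: 15 C6 4-acetoxybenzoate
Product: 16 target CNP0188626.1
Conditions: NH4OAc, MeOH/H2O (4:1), rt
Reagents that add atoms: none
Why: Chemoselective hydrolysis of the phenolic acetate, aryl acetates being far more labile than the alkyl angelate and aroate under neutral ammonium acetate buffering.

**Compound list**
1 | 2,5-dimethylphenol | Cc1ccc(C)c(O)c1 | starting material
2 | tert-butyl(2,5-dimethylphenoxy)dimethylsilane | Cc1ccc(C)c(O[Si](C)(C)C(C)(C)C)c1 | intermediate
3 | tert-butyl[(2,5-dimethylcyclohexa-1,4-dien-1-yl)oxy]dimethylsilane | CC1=CCC(C)=C(O[Si](C)(C)C(C)(C)C)C1 | intermediate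
4 | ethyl 1-[(tert-butyldimethylsilyl)oxy]-3,6-dimethylbicyclo[4.1.0]hept-3-ene-7-carboxylate; ester exo (on the cyclopropane cis to OTBS and to the C6 methyl); enantiomer as in the SMILES | CC(C)(C)[Si](C)(C)O[C@]12CC(C)=CC[C@@]1(C)[C@@H]2C(=O)OCC | intermediate
5 | N-methoxy-N-methylamide corresponding to 4 (same configuration) | CC(C)(C)[Si](C)(C)O[C@]12CC(C)=CC[C@@]1(C)[C@@H]2C(=O)N(C)OC | intermediate (not isolated)
6 | 1-{exo-1-[(tert-butyldimethylsilyl)oxy]-3,6-dimethylbicyclo[4.1.0]hept-3-en-7-yl}-2-methylpropan-1-one | CC(C)(C)[Si](C)(C)O[C@]12CC(C)=CC[C@@]1(C)[C@@H]2C(=O)C(C)C | intermediate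
7 | 3-{exo-1-[(tert-butyldimethylsilyl)oxy]-3,6-dimethylbicyclo[4.1.0]hept-3-en-7-yl}-4-methylpent-1-en-3-ol; carbinol configuration as in the SMILES (OH syn to the OTBS-bearing carbon, vinyl on the side of the methyl-bearing carbon) | CC(C)(C)[Si](C)(C)O[C@]12CC(C)=CC[C@@]1(C)[C@@H]2[C@](O)(C(C)C)C=C | intermediate
8 | B-alkyl-9-borabicyclo[3.3.1]nonane from 7 (boron on the terminal carbon; drawn with the free hydroxyl) | CC(C)(C)[Si](C)(C)O[C@]12CC(C)=CC[C@@]1(C)[C@@H]2[C@](O)(C(C)C)CCB1C2CCCC1CCC2 | intermediate (not isolated)
9 | 3-{exo-1-[(tert-butyldimethylsilyl)oxy]-3,6-dimethylbicyclo[4.1.0]hept-3-en-7-yl}-4-methylpentane-1,3-diol | CC(C)(C)[Si](C)(C)O[C@]12CC(C)=CC[C@@]1(C)[C@@H]2[C@](O)(C(C)C)CCO | intermediate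
10 | 3-{exo-1-[(tert-butyldimethylsilyl)oxy]-3,6-dimethylbicyclo[4.1.0]hept-3-en-7-yl}-3-hydroxy-4-methylpentanal | CC(C)(C)[Si](C)(C)O[C@]12CC(C)=CC[C@@]1(C)[C@@H]2[C@](O)(C(C)C)CC=O | intermediate
11 | cyclic methylaluminium 1,3-dialkoxide of 12 (aluminium bridges the C2 and C4 oxygens) | C[Al]1O[C@@H]2C[C@](C(C)C)(O1)[C@@H]3C(=O)CC(C)=CC[C@@]23C | intermediate (not isolated)
12 | 1,3-dihydroxy-6,8a-dimethyl-3-(propan-2-yl)-1,2,3,3a,8,8a-hexahydroazulen-4(5H)-one; trans-fused; 1-OH, 3-OH and 8a-CH3 on one face, H-3a and isopropyl on the other (daucane C2/C4 diol, C6 ketone) | O[C@@H]1C[C@@](O)(C(C)C)[C@@H]2C(=O)CC(C)=CC[C@]21C | intermediate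
13 | 1-O-[(Z)-2-methylbut-2-enoyl] ester (angelate) of 12 | C/C=C(/C)C(=O)O[C@@H]1C[C@@](O)(C(C)C)[C@@H]2C(=O)CC(C)=CC[C@]21C | intermediate
14 | 4-alcohol of 13 (azulene C4 = daucane C6); new OH on the face of H-3a, anti to the tertiary OH | C/C=C(/C)C(=O)O[C@@H]1C[C@@](O)(C(C)C)[C@@H]2[C@@H](O)CC(C)=CC[C@]21C | intermediate
15 | 4-O-(4-acetoxybenzoyl) ester of 14 | C/C=C(/C)C(=O)O[C@@H]1C[C@@](O)(C(C)C)[C@@H]2[C@@H](OC(=O)c3ccc(OC(C)=O)cc3)CC(C)=CC[C@]21C | intermediate
16 | CNP0188626.1: trans-fused daucane with C2 angelate, C4 tertiary OH and isopropyl, C6 4-hydroxybenzoate; O2, O4 and the C1 methyl on one face, H5, isopropyl and O6 on the other | C/C=C(/C)C(=O)O[C@@H]1C[C@@](O)(C(C)C)[C@@H]2[C@@H](OC(=O)c3ccc(O)cc3)CC(C)=CC[C@]21C | target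

**Total step count:** 12
**Longest linear sequence:** 12 steps (from 2,5-dimethylphenol)

**Steps most likely to fail**

Step 8 (proposed new method). Ionisation of the tertiary cyclopropylcarbinyl C4–O bond with cyclopropylcarbinyl–homoallyl fragmentation of the C5–C6 bond, or methyl transfer from aluminium to the chelated aldehyde, may outrun the sterically demanding invertive attack at the fully substituted C1. The fallback uses known chemistry and forms the bond by a radical instead of a polar path; it sets out from 10 and comes back at 12. Treatment of 10 with FeCl3 in DMF at 0 °C, the established oxidative ring enlargement of 1-siloxybicyclo[n.1.0]alkanes to 3-chlorocycloalkanones, cleaves the same C1–C6 bond through the more stable tertiary radical and should give the tertiary β-chloro ketone 3-(2-chloro-2,5-dimethyl-7-oxocyclohept-4-en-1-yl)-3-hydroxy-4-methylpentanal F1. Slow addition of Bu3SnH/AIBN (benzene, 80 °C) then regenerates the C1 radical, which closes the five-membered ring by the known 5-exo cyclisation of an alkyl radical onto an aldehyde carbonyl. The stereochemical relay from the cyclopropane is given up, so 12 would have to be separated from its C1 and C2 isomers.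

Step 3. Enantiofacial discrimination and exo/endo control by the copper carbene may be weak on a tetrasubstituted silyl enol ether. The fallback replaces pure catalyst control by auxiliary control with separable diastereomers; it sets out from 3 and comes back at 6. Cyclopropanation of 3 with (1R,2S,5R)-menthyl diazoacetate under the same copper catalyst (or Rh2(OAc)4) should give diastereomeric menthyl esters, from which the exo ester (1R,2S,5R)-menthyl 1-[(tert-butyldimethylsilyl)oxy]-3,6-dimethylbicyclo[4.1.0]hept-3-ene-7-carboxylate F2, with the cyclopropane configuration of 4, is isolated by chromatography or crystallisation. The conditions of step 4 then convert it through Weinreb amide 5 into 6.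

Step 5. Facial selectivity of the vinyl transfer may be poor or reversed (attack past the OTBS group or through the other carbonyl rotamer), and the hindered ketone may enolise. The fallback introduces the two carbon substituents of C4 in the opposite order, which inverts the sense of induction; it sets out from 4 and comes back at 7. Compound 4 is taken through Weinreb amide 5 as in step 4 but treated with ethynylmagnesium bromide to give the ynone 1-{exo-1-[(tert-butyldimethylsilyl)oxy]-3,6-dimethylbicyclo[4.1.0]hept-3-en-7-yl}prop-2-yn-1-one F3. Addition of iPrMgCl/CeCl3 (THF, −78 °C) should give the propargylic alcohol 3-{exo-1-[(tert-butyldimethylsilyl)oxy]-3,6-dimethylbicyclo[4.1.0]hept-3-en-7-yl}-4-methylpent-1-yn-3-ol F4, and Lindlar semihydrogenation (H2, Pd/CaCO3 poisoned with Pb(OAc)2, quinoline) would give 7.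

**Further compounds**
F1 | step 8 | 3-(2-chloro-2,5-dimethyl-7-oxocyclohept-4-en-1-yl)-3-hydroxy-4-methylpentanal (either configuration at the chlorine-bearing carbon) | O=CC[C@@](O)(C(C)C)[C@@H]1C(=O)CC(C)=CCC1(C)Cl
F2 | step 3 | (1R,2S,5R)-menthyl exo-1-[(tert-butyldimethylsilyl)oxy]-3,6-dimethylbicyclo[4.1.0]hept-3-ene-7-carboxylate | CC(C)(C)[Si](C)(C)O[C@]12CC(C)=CC[C@@]1(C)[C@@H]2C(=O)O[C@@H]1C[C@H](C)CC[C@H]1C(C)C
F3 | step 5 | 1-{exo-1-[(tert-butyldimethylsilyl)oxy]-3,6-dimethylbicyclo[4.1.0]hept-3-en-7-yl}prop-2-yn-1-one | CC(C)(C)[Si](C)(C)O[C@]12CC(C)=CC[C@@]1(C)[C@@H]2C(=O)C#C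
F4 | step 5 | 3-{exo-1-[(tert-butyldimethylsilyl)oxy]-3,6-dimethylbicyclo[4.1.0]hept-3-en-7-yl}-4-methylpent-1-yn-3-ol | CC(C)(C)[Si](C)(C)O[C@]12CC(C)=CC[C@@]1(C)[C@@H]2[C@](O)(C(C)C)C#C
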